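Readings and results come from a simulation for an exercise; scatter was added.

The ratio at 8.0 s cannot be read off, because neither earlier run was sampled before 4.00 min, so it has to be reckoned.

| flask | starting material | reagent | free catalyst | impurity | remark | time |
|---|---|---|---|---|---|---|
| theta | 35 mM | 52.5 mM | 35 µM | 8.5 µM | run made earlier |  |
| zeta | 35 mM | 52.5 mM | 35 µM | 13 µM | run made earlier |  |
| flask | 35 mM | 52.5 mM | 35 µM | 6.1 µM |  | 40 min |

| run | time / min | isomer of the product / % | target / % |
|---|---|---|---|
| theta | 4.00 | 7 | 50 |
| theta | 12.0 | 15 | 64 |
| theta | 20.0 | 15 | 60 |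
| theta | 30.0 | 23 | 57 |
| theta | 50.0 | 25 | 54 |
| zeta | 10.0 | 15 | 59 |
| zeta | 20.0 | 17 | 58 |
| zeta | 30.0 | 19 | 59 |
| zeta | 40.0 | 25 | 53 |
| zeta | 50.0 | 24 | 57 |

(scatter of a reading: 1.5 percentage points)

1. ratio of isomer of the product to target at 8.0 s
2. ratio of isomer of the product to target at 40 min
3. which of isomer of the product and target there is more of at 40 min

- the numbers in the tables scatter by 1.5 percentage points (one standard deviation)

What do you follow? The ratio r of isomer of the product to target.

May theta and zeta be pooled? With care. At 50.0 min, r reads 0.463 in theta and 0.421 in zeta, a gap that a scatter of 1.5 percentage points per reading allows. But the flask's 6.1 µM of impurity lies below both tested charges, so pooling stays an assumption.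

And r at 40 min? I replace the curve by a mean. The 5 readings from 30.0 min to 50.0 min have a mean time of 40.0 min and a mean r of 0.416. Target stays ahead, because that is below one.

And the start? A straight line from 0.140 at 4.00 min to that mean rises 0.00767 min⁻¹ and reaches 0.110 at 8.0 s.

Is that line fair? No. The pooled readings near 11.0 min give 0.244, an early slope of 0.0149 min⁻¹, twice the mean one. With the early slope I commit to 0.0824. The weak spot is the isomer reading at 4.00 min: 7%, give or take 1.5 points.

What do you carry on? The mean climb c, the rise of r per minute averaged from the first moments to 40 min: 0.00837 min⁻¹.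

The forecast gives 0.12, 0.41 and target ahead: “Extrapolating back from later times gives an intercept near 0.12”. My early value is lower.

The flask gives 0.0838 and 0.430, with target ahead, 54.8% to 23.6%.

    starting material + reagent ⇌ isomer of the product (K = 57.7 M⁻¹, k = 0.00780 M⁻¹ s⁻¹)
    free catalyst + impurity → spent catalyst B (k = 16500 M⁻¹ s⁻¹)
    2 free catalyst → spent catalyst A (k = 8.90 M⁻¹ s⁻¹)
    target + free catalyst ⇌ isomer of the product + free catalyst, rate k4*[free catalyst]*[target] forward; the back reaction follows from the equilibrium constant (k = 10.1 M⁻¹ s⁻¹)
    starting material + reagent ⇌ target (K = 100 M⁻¹, k = 0.0946 M⁻¹ s⁻¹)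

The flask's own c is 0.00868 min⁻¹, beside the 0.00837 min⁻¹ read from the runs. For the neighbour charged with 140 mM of starting material, 0.00837 min⁻¹ laid on its 0.0839 gives 0.418, and that flask gives 0.447. By 4.00 min the flask's impurity stood at 0% with 17.4% of the catalyst as spent catalyst B, while the direct steps, at a selectivity factor of 12, had brought starting material to 43.2%. From 20.0 min to 40.0 min starting material went from 23.1% to 21.7%, target from 58.8% to 54.8% and isomer of the product from 18.0% to 23.6%, as free catalyst fell from 51.0% to 36.9%.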